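The numbers of this flask stand for no real mixture.

3 questions stood on 2 flasks that differ in their free monomer.

    free monomer + initiator → living end + monomer in chains (k1 = 0.074 /M/min)
    free monomer + living end → monomer in chains + living end, rate k2*[living end]*[free monomer] (k2 = 0.039 /M/min)
    living end + transfer agent → dead chain (k3 = 0.013 /M/min)
    living end → dead end (k4 = 0.0026 /min)
    protic impurity + free monomer → quenched substrate (k5 = 0.015 /M/min)

| flask | free monomer | transfer agent | protic impurity | initiator | time |
|---|---|---|---|---|---|
| delta | 1.0 M | 0.0300 M | 0.0200 M | 50 mM | 12 h |
| eta | 0.50 M | 0.0300 M | 0.0200 M | 50 mM | 12 h |

1. which of the two ends with the longer chains by the average number of monomer units in a chain (chains begun, living or dead) ("neither" if they lie within 10%) (delta / eta / neither)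
2. average number of monomer units in a chain (chains begun, living or dead) at the end, delta
3. average number of monomer units in a chain (chains begun, living or dead) at the end, eta

- the average divides the monomer in chains by the number of chains begun, living and dead together
- run time (delta): 12 h

I looked for what stays nearly constant. On its charge of free monomer, the initiator in eta lasts about 27.0 min, far less than the run, so I began the chains at once, as many as the initiator charged. With the transfer agent at its charge, I reckoned that 13.0% of the living ends go by it. That made 0.00650 M against its charge of 0.0300 M, so I froze it at its charge. The ends then decay pseudo-first-order:

loss rate of an end = 0.0026 /min + 0.013 /M/min × 0.0300 M = 0.00299 /min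

I took one monomer per chain begun. I also took off the whole impurity, whose half-life by its own step, with free monomer held at its charge in delta, is 0.77 h, far below the run. The rest of the monomer decays by the exponential of the living ends summed over time. In delta:

ends that do not die: length 15.0

ends that die at once: length 1.00

The real flask lies between, since an end lasts 334 min on average, less than the run but not zero:

0.039 /M/min × 50 mM × (1 − 0.116) / 0.00299 /min = 0.576

I call this the reach, the propagation constant times the living ends summed over the run. Free monomer does not enter this sum, so I gave both flasks the same reach.

length = (charge − impurity − (charge − initiator − impurity) × exp(−reach)) / initiator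

delta: 9.15; eta: 4.77

The forecast chose delta, with 9.1 (8.7 to 9.5) and 4.7 (4.4 to 5), on the ground that “the average length roughly tracks the starting monomer”. Its eta stood below mine.

The simulation gave delta, with 9.19 in delta and 4.82 in eta.

In delta the reach leaves 52.3% of the free monomer charged, and the flask held 52.0% at 12.0 h. The neighbour is eta with 0.30 M of free monomer, read at the same time. I carried the reach over unchanged, 0.576. It gave 43.1% free monomer and a length of 3.02. That flask held 42.9% free monomer, kept 15.5% of its protic impurity, and its chains averaged 3.09.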